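(The earlier runs and the new flask are calculated on assumed constants; the scatter is artificial.)

**Target and order.** Target rises early in Friday's run while substrate falls, so the first question here is which concentration sets the order of that fall.

| flask | substrate | reagent | temperature | remark | time |
|---|---|---|---|---|---|
| Friday's | 0.25 M | 1 M | 70 °C | run made earlier |  |
| dawn | 0.50 M | 1.00 M | 70 °C |  | 2.0 h |
| noon | 0.50 M | 1.00 M | 30 °C |  | 2.0 h |
| summer | 0.50 M | 1.00 M | 10 °C |  | 2.0 h |
| spring | 0.50 M | 1.00 M | 50 °C |  | 2.0 h |

Friday's run (percent of the substrate charged)

| time / min | target / % | substrate / % |
|---|---|---|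
| 4.00 | 44.5 | 31.4 |
| 8.00 | 73.4 | 10.2 |
| 12.0 | 82.2 | 3.0 |
| 15.0 | 84.3 | 3.0 |
| 20.0 | 82.4 | 1.7 |
| 25.0 | 78.2 | 0.6 |

(standard deviation of a reading: 1 percentage point)

- the earlier runs were read with a standard deviation of 1 percentage point
- the earlier runs do not show what temperature does; that part of a forecast is a guess

- the best flask by amount of target, in percent of the substrate charged; "all alike" if 1.5 percentage points covers them all (dawn / noon / summer / spring / all alike)
- amount of target at the end, in percent of the substrate charged, dawn
- amount of target at the end, in percent of the substrate charged, noon
- amount of target at the end, in percent of the substrate charged, summer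
- amount of target at the end, in percent of the substrate charged, spring

**Bench rule.** Friday's flask holds reagent and substrate in a ratio of 4.00, so the bench rule (pseudo-first-order) takes c(reagent) as constant and reads one constant off c(substrate). The reading at 4.00 min gives 0.290 min⁻¹, and the reading at 12.0 min gives 0.292 min⁻¹, both with the readings' scatter. Dawn charges the same c(reagent) at the same temperature, so the rule promises a substrate half-life of 2.39 min.

**The border.** The new flasks have a ratio of 2.00, smaller than Friday's. No reagent was read, so this reckoning assumes that reagent enters the rate and that each substrate uses one reagent, which makes substrate the limiting reagent. The number to watch is then the reagent floor: 50.0%, the share of its charge that reagent keeps once every substrate has reacted. Friday's floor is 75.0%, higher than the new flasks', so on this assumption the constant does not carry over unchanged. On the floor, this reckoning puts dawn's constant at 0.145 min⁻¹ and its half-life at 4.78 min, still far shorter than the 2.0 h of the run. Dawn should therefore end with reagent at the floor. This reckoning gives no yield.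

**The forecast.** The forecast expects dawn 36%, noon 55%, summer 4% and spring 75%, and names spring best: “At 50 °C, conversion is complete and decay is mild”.

**The result.** Dawn gives 39.5%, noon 17.9%, summer 0.225% and spring 88.3%, so spring leads.

    substrate + reagent → intermediate + released group (k = 0.330 L mol⁻¹ min⁻¹, Ea = 81.0 kJ mol⁻¹)
    intermediate → target (k = 0.480 min⁻¹, Ea = 95.0 kJ mol⁻¹)
    target ⇌ isomer of the product (K = 2.00, k = 0.0140 min⁻¹, Ea = 117 kJ mol⁻¹, ΔH = −54.0 kJ mol⁻¹)
    (constants at 70 °C)

**Rest or not.** Spring ends with substrate at 1.7% and reagent at 51%, just above the floor of 50.0%. Ten times the time brings spring's reagent to 50.0%, yet target drops from 88.3% to 33.1% while isomer of the product climbs from 8.40% to 66.9%. Spring's relaxation half-life of target and isomer of the product, 9.04 h, is long against the time; spring's reagent stands near its floor, but the flask is not at rest. Dawn has reagent on the floor at 50%, and its target still slips from 39.5% to 33.3% after 20.0 h.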